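How much target stands after 40 min in each of the four flasks that differ in their charge of starting material, with the other charges the same?

| flask | starting material | second substrate | third substrate | solid reagent | remark | time |
|---|---|---|---|---|---|---|
| elm | 12 mM | 22 mM | 44 mM (in portions, 2) | 110 mM | run made earlier; portions every 3.0 min |  |
| maple | 260 mM | 22 mM | 44 mM (in portions, 2) | 110 mM | run made earlier; portions every 3.0 min |  |
| ochre | 15 mM | 22.0 mM | 44.0 mM (in portions, 2) | 110 mM | the portions of third substrate follow each other after 3.0 min, the first at the start | 40 min |
| red | 40 mM | 22.0 mM | 44.0 mM (in portions, 2) | 110 mM | the portions of third substrate follow each other after 3.0 min, the first at the start | 40 min |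
| grey | 120 mM | 22.0 mM | 44.0 mM (in portions, 2) | 110 mM | the portions of third substrate follow each other after 3.0 min, the first at the start | 40 min |
| blue | 400 mM | 22.0 mM | 44.0 mM (in portions, 2) | 110 mM | the portions of third substrate follow each other after 3.0 min, the first at the start | 40 min |

- [target] at the end for ochre, red, grey, blue, in this order
- the shape of the row from first to last (rises all the way / falls, then rises / falls all the way / hardly changes / rises, then falls)

- solid reagent is a solid; its amount is given per volume of the solution
- the numbers in the tables scatter by 1.5 percentage points (one standard deviation)
- at the start none of the solid reagent is in solution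
- "hardly changes" means that all values lie within two and a half points (for a concentration: within two and a half percent of the largest)

| run | time / min | target / % |
|---|---|---|
| elm | 4.00 | 2 |
| elm | 10.0 | 2 |
| elm | 20.0 | 10 |
| elm | 30.0 | 18 |
| maple | 2.50 | 0 |
| maple | 5.00 | 1 |
| maple | 12.0 | 2 |
| maple | 30.0 | 9 |

(readings scatter by 1.5 percentage points)

I read the last rows of the two tables against each other. At 30.0 min elm shows 18 % and maple 9 %, half the percentage, but maple's percentage is taken of a larger charge. In millimolar terms, elm holds 2.16 mM and maple 23.4 mM. The load rose by a factor of 21.7 and the target by a factor of 10.8, so the factor on the target is smaller than the factor on the load. The ratio of the two logarithms gives 0.775. This is the load exponent, an apparent order: the percent gain in target per percent gain in charge.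

Elm gained 8 percentage points between its last two readings. If that pace holds to 40 min, elm reaches 3.12 mM. Scaling this by the load ratio raised to the exponent, I expect 3.71 mM, 7.93 mM, 18.6 mM and 47.2 mM. I hold the last loosely, since blue's load lies beyond maple's.

The forecast reads nearly the same exponent, 0.75, but says “the second substrate caps the target near 22 mM”. It gives 3.6 mM, 7.5 mM, 14 mM and 20 mM, a row that rises all the way. At blue my figure is higher than the forecast's.

The flasks give 3.78 mM, 9.08 mM, 20.3 mM and 33.9 mM, a row that rises all the way.

    starting material + partner → target (k = 0.0100 L mol⁻¹ s⁻¹)
    second substrate + partner → second product (k = 0.00660 L mol⁻¹ s⁻¹)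
    third substrate + partner → third product (k = 0.00540 L mol⁻¹ s⁻¹)
    solid reagent ⇌ partner, rate k4*(cs4 - [partner]) while solid is left; crystals form when [partner] > cs4 (solubility = 42.0 mM, k = 4.50 × 10⁻⁴ s⁻¹)

Carried from ochre's result, the exponent gives 18.9 mM for grey, which stands at 20.3 mM. Carried from grey, it gives 51.6 mM for blue, which stands at 33.9 mM. In ochre the solid reagent dissolved down to 70.6 % of its charge by 40.0 min, while partner built up to 18.3 mM. In blue the solid went further, to 62.4 %, yet partner stood at 4.19 mM, while starting material became target and second substrate still stood at 94.3 % of its charge.

Readings and results stem from a simulated flask on assumed constants; scatter was added.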